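**Plan**

- The target is a depside. Ring A (acyl carbon on C1, heptyl on C2, oxygens on C4 and C6) is a resorcylate, the folding pattern of a 3,5,7-triketo ester, and its hindered C1 carbonyl is esterified to the C4 oxygen of ring B. Ring A can therefore be grown on the ester after the C–O bond already exists.
- Retrosynthesis: remove the benzyl group from the ring B acid and the methyl group from the ring A C4 oxygen, then cut the ring A C1–C2 bond (aldol) and the depside acyl C–O bond (acylketene plus phenol). This gives a diketo-dioxinone and the ring B phenol.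
- Ring B is cut at C1–C6 and C2–C3 (Diels–Alder of benzyl dec-2-ynoate with 1,1-dimethoxy-3-(trimethylsilyloxy)buta-1,3-diene). The dioxinone side chain is cut at its two ketone α-bonds (acetylation, then octanoylation).
- Forward: ring B is made first, the ester bond second and ring A third in the same flask, followed by O-methylation and hydrogenolysis.
- The target has no stereocentre. Only regiochemistry must be controlled: cycloaddition polarity for ring B, and hydrogen bonding of the ring A C6 hydroxyl for the mono-methylation.

Key step: step 8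

Remark: the 1,3-dicarbonyl intermediates are written as keto tautomers although they will be largely enolised; the target is achiral, so no stereocontrol is required.

Step 1
Reactants: 1 2,2,6-trimethyl-4H-1,3-dioxin-4-one; 2 acetyl chloride
Product: 3 2,2-dimethyl-6-(2-oxopropyl)-4H-1,3-dioxin-4-one
Conditions: LiN(SiMe3)2, THF, −78 °C (2 equiv of enolate per acyl chloride); then 2; aq. NH4Cl
Reagents that add atoms: none
Why: γ-Deprotonation of 1 gives the lithium dienolate, which is C-acylated at the exocyclic carbon by acetyl chloride (crossed Claisen-type acylation), the second equivalent of enolate absorbing the proton of the more acidic product.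

Step 2
Reactants: 4 octanoyl chloride
Product: 5 N-methoxy-N-methyloctanamide
Conditions: MeNH(OMe)·HCl, Et3N, CH2Cl2, 0 °C to rt
Reagents that add atoms: N,O-dimethylhydroxylamine hydrochloride, CNOC.Cl
Why: Amide formation from an acid chloride and an amine salt (Schotten–Baumann-type acylation) is routine and gives an acyl donor that stops at the ketone stage in the next step.

Step 3
Reactants: 3 2,2-dimethyl-6-(2-oxopropyl)-4H-1,3-dioxin-4-one; 5 N-methoxy-N-methyloctanamide
Product: 6 2,2-dimethyl-6-(2,4-dioxoundecyl)-4H-1,3-dioxin-4-one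
Conditions: LiN(i-Pr)2 (2.2 equiv), THF, −78 °C; then 5, −78 to −20 °C; cold 1 M HCl quench
Reagents that add atoms: none
Why: Double deprotonation of 3 gives a dianion whose terminal, methyl-derived carbanion is the more reactive site and undergoes Claisen-type acylation by the N-methoxy-N-methylamide, the chelated tetrahedral adduct surviving until the quench so that over-addition is avoided.

Step 4
Reactants: 7 non-1-yne
Product: 8 benzyl dec-2-ynoate
Conditions: n-BuLi, THF, −78 °C; then ClCO2Bn, −78 °C to rt
Reagents that add atoms: benzyl chloroformate, O=C(Cl)OCc1ccccc1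
Why: Lithiation of the terminal alkyne and acylation of the acetylide with a chloroformate is the standard alkynoate synthesis.

Step 5
Reactants: 9 1,1-dimethoxyethene; 2 acetyl chloride
Product: 10 4,4-dimethoxybut-3-en-2-one
Conditions: Et3N, Et2O, 0 °C to rt
Reagents that add atoms: none
Why: The nucleophilic methylene carbon of the ketene acetal is C-acylated by the acid chloride and the resulting dimethoxycarbenium ion is deprotonated by the amine, the established acylation of ketene acetals to acylketene acetals.

Step 6
Reactants: 10 4,4-dimethoxybut-3-en-2-one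
Product: 11 1,1-dimethoxy-3-(trimethylsilyloxy)buta-1,3-diene
Conditions: Me3SiCl, Et3N, ZnCl2 (cat.), PhMe, 40 °C
Reagents that add atoms: chlorotrimethylsilane, C[Si](C)(C)Cl
Why: ZnCl2-catalysed enolisation and O-silylation of the methyl ketone (silyl enol ether formation) should give the cross-conjugated 2-silyloxydiene, as for related 1-alkoxy-3-silyloxybutadienes.

Step 7
Reactants: 8 benzyl dec-2-ynoate; 11 1,1-dimethoxy-3-(trimethylsilyloxy)buta-1,3-diene
Product: 14 benzyl 2-heptyl-4-hydroxy-6-methoxybenzoate, via Diels–Alder cycloadduct 12 (not isolated), via aryl trimethylsilyl ether 13 (not isolated)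
Conditions: PhMe, 110 °C, sealed tube, excess 11; then 1 M HCl, THF, rt
Reagents that add atoms: none
Why: Diels–Alder cycloaddition of the electron-rich diene with the alkynoate should join the nucleophilic CH2 terminus of 11 to the heptyl-bearing β-carbon and the ketene acetal carbon to the α-carbon, after which loss of methanol from 12 aromatises the ring and acid cleaves the silyl ether of 13, placing methoxy ortho and the free hydroxyl para to the benzyl ester.

Step 8
Reactants: 6 2,2-dimethyl-6-(2,4-dioxoundecyl)-4H-1,3-dioxin-4-one; 14 benzyl 2-heptyl-4-hydroxy-6-methoxybenzoate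
Product: 18 benzyl 2-heptyl-4-[(2-heptyl-4,6-dihydroxybenzoyl)oxy]-6-methoxybenzoate, via acylketene 15 (not isolated), via aryl triketo ester 16 (not isolated), via cyclic aldol adduct 17 (not isolated)
Conditions: PhMe, 110 °C, short heating, about 0.2 M; cool, then Et3N, CH2Cl2, rt; then 1 M HCl (aq.), rt
Reagents that add atoms: none
Why: Thermal retro-[4+2] of the dioxinone ring of 6 expels acetone and leaves acylketene 15, whose sp carbon is captured by the unhindered C4 phenol of 14, so the depside C–O bond is made before ring A and its two ortho substituents exist. The closest known reaction type is dioxinone thermolysis with capture of the acylketene by an alcohol or phenol, followed by base-mediated aldol aromatisation of the 3,5,7-triketo ester to a resorcylate. Triethylamine enolises C2 of 16 (chain numbering, C1 = ester carbonyl), which adds to the C7 ketone in a 6-(enolendo)-exo-trig aldol to give 17, and loss of water with enolisation closes ring A as the 2-heptyl-4,6-dihydroxybenzoate. No stereocentre remains in the product, since the carbinol carbon of 17 is erased on dehydration. The step needs the C2-to-C7 carbocyclisation to outrun attack of the C5 enol oxygen or of C6 on the aryl ester carbonyl (pyrone or acylphloroglucinol formation with loss of the phenoxide of 14); the higher electrophilicity of the ketone, the acidity of C2 between ester and ketone, and a weak amine base in an aprotic solvent at room temperature should secure this. The octanoyl-derived C7 fixes the heptyl group ortho to the ester, and the C6 hydroxyl emerges hydrogen-bonded to the ester carbonyl.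

Step 9
Reactants: 18 benzyl 2-heptyl-4-[(2-heptyl-4,6-dihydroxybenzoyl)oxy]-6-methoxybenzoate
Product: 19 benzyl 2-heptyl-4-[(2-heptyl-6-hydroxy-4-methoxybenzoyl)oxy]-6-methoxybenzoate
Conditions: MeI (1.1 equiv), K2CO3, acetone, rt
Reagents that add atoms: iodomethane, CI
Why: Williamson etherification should take place only at the ring A C4 hydroxyl, the more acidic and non-chelated phenol, because the C6 hydroxyl is hydrogen-bonded to the depside carbonyl and ring B carries no free hydroxyl.

Step 10
Reactants: 19 benzyl 2-heptyl-4-[(2-heptyl-6-hydroxy-4-methoxybenzoyl)oxy]-6-methoxybenzoate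
Product: 20 2-heptyl-4-[(2-heptyl-6-hydroxy-4-methoxybenzoyl)oxy]-6-methoxybenzoic acid
Conditions: H2 (1 atm), Pd/C, EtOAc, rt
Reagents that add atoms: none
Why: Catalytic hydrogenolysis of the benzyl ester is neutral and leaves the aryl ester, the methyl ethers and the arenes untouched, the usual way to unmask the acid of a depside.

**Compound list**

1 | 2,2,6-trimethyl-4H-1,3-dioxin-4-one | CC1=CC(=O)OC(C)(C)O1 | starting material
2 | acetyl chloride | CC(Cl)=O | starting material
3 | 2,2-dimethyl-6-(2-oxopropyl)-4H-1,3-dioxin-4-one | CC(=O)CC1=CC(=O)OC(C)(C)O1 | intermediate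
4 | octanoyl chloride | CCCCCCCC(Cl)=O | starting material
5 | N-methoxy-N-methyloctanamide | CCCCCCCC(=O)N(C)OC | intermediate
6 | 2,2-dimethyl-6-(2,4-dioxoundecyl)-4H-1,3-dioxin-4-one | CCCCCCCC(=O)CC(=O)CC1=CC(=O)OC(C)(C)O1 | intermediate
7 | non-1-yne | C#CCCCCCCC | starting material
8 | benzyl dec-2-ynoate | CCCCCCCC#CC(=O)OCc1ccccc1 | intermediate
9 | 1,1-dimethoxyethene | C=C(OC)OC | starting material
10 | 4,4-dimethoxybut-3-en-2-one | CC(=O)C=C(OC)OC | intermediate
11 | 1,1-dimethoxy-3-(trimethylsilyloxy)buta-1,3-diene | COC(OC)=CC(=C)O[Si](C)(C)C | intermediate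
12 | benzyl 2-heptyl-6,6-dimethoxy-4-(trimethylsilyloxy)cyclohexa-1,4-diene-1-carboxylate | CCCCCCCC1=C(C(=O)OCc2ccccc2)C(OC)(OC)C=C(O[Si](C)(C)C)C1 | intermediate
13 | benzyl 2-heptyl-6-methoxy-4-(trimethylsilyloxy)benzoate | CCCCCCCc1cc(O[Si](C)(C)C)cc(OC)c1C(=O)OCc1ccccc1 | intermediate
14 | benzyl 2-heptyl-4-hydroxy-6-methoxybenzoate | CCCCCCCc1cc(O)cc(OC)c1C(=O)OCc1ccccc1 | intermediate
15 | tetradec-1-ene-1,3,5,7-tetrone (acylketene) | CCCCCCCC(=O)CC(=O)CC(=O)C=C=O | intermediate
16 | benzyl 2-heptyl-6-methoxy-4-[(3,5,7-trioxotetradecanoyl)oxy]benzoate | CCCCCCCC(=O)CC(=O)CC(=O)CC(=O)Oc1cc(CCCCCCC)c(C(=O)OCc2ccccc2)c(OC)c1 | intermediate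
17 | benzyl 2-heptyl-4-[(2-heptyl-2-hydroxy-4,6-dioxocyclohexane-1-carbonyl)oxy]-6-methoxybenzoate (mixture of stereoisomers, transient) | CCCCCCCC1(O)CC(=O)CC(=O)C1C(=O)Oc1cc(CCCCCCC)c(C(=O)OCc2ccccc2)c(OC)c1 | intermediate
18 | benzyl 2-heptyl-4-[(2-heptyl-4,6-dihydroxybenzoyl)oxy]-6-methoxybenzoate | CCCCCCCc1cc(O)cc(O)c1C(=O)Oc1cc(CCCCCCC)c(C(=O)OCc2ccccc2)c(OC)c1 | intermediate
19 | benzyl 2-heptyl-4-[(2-heptyl-6-hydroxy-4-methoxybenzoyl)oxy]-6-methoxybenzoate | CCCCCCCc1cc(OC)cc(O)c1C(=O)Oc1cc(CCCCCCC)c(C(=O)OCc2ccccc2)c(OC)c1 | intermediate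
20 | 2-heptyl-4-[(2-heptyl-6-hydroxy-4-methoxybenzoyl)oxy]-6-methoxybenzoic acid | CCCCCCCc1cc(OC)cc(O)c1C(=O)Oc1cc(CCCCCCC)c(C(=O)O)c(OC)c1 | target

**Step count and risks**

Total step count: 10. Longest linear sequence: 6 steps (steps 5, 6, 7, 8, 9, 10).

Steps most likely to fail:

Step 8. The risk is loss of chemoselectivity after ketene capture. The aryl ester of 16 is an activated acyl donor, so lactonisation through the C5 enol oxygen to a 4-hydroxy-2-pyrone, or Claisen closure from C6 to an acylphloroglucinol, each with expulsion of the ring B phenoxide, may compete with the C2-to-C7 aldol. The ketene may also be captured by its own enol before the phenol adds, and prolonged heating may reverse the phenol addition. The fallback builds ring A on a simple ester and forms the depside bond by classical acylation. It sets out from 6: thermolysis with allyl alcohol (PhMe, 110 °C) would give allyl 3,5,7-trioxotetradecanoate F1, which Et3N would cyclise through allyl 2-heptyl-2-hydroxy-4,6-dioxocyclohexane-1-carboxylate F2 to allyl 2-heptyl-4,6-dihydroxybenzoate F3. MeI and K2CO3 in acetone would methylate the free C4 hydroxyl to give allyl 2-heptyl-6-hydroxy-4-methoxybenzoate F4. Pd(PPh3)4 (zerovalent palladium) with morpholine would then remove the allyl group to give 2-heptyl-6-hydroxy-4-methoxybenzoic acid F5. Condensation of this acid with phenol 14 by trifluoroacetic anhydride in toluene (mixed-anhydride acylation of the phenol) would give 19, where the route is rejoined.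

Step 7. The risk is a sluggish cycloaddition of the β-alkyl alkynoate, with desilylation or polymerisation of the diene outpacing ring formation. The fallback makes ring B by the same polyketide-type aromatisation and differentiates its two hydroxyls by protection. It sets out from 6: thermolysis with benzyl alcohol would give benzyl 3,5,7-trioxotetradecanoate F6, which Et3N would cyclise through benzyl 2-heptyl-2-hydroxy-4,6-dioxocyclohexane-1-carboxylate F7 to benzyl 2-heptyl-4,6-dihydroxybenzoate F8. Allyl bromide and K2CO3 (acetone, rt) would etherify only the non-chelated C4 hydroxyl, giving benzyl 2-heptyl-6-hydroxy-4-(prop-2-en-1-yloxy)benzoate F9. MeI and K2CO3 in DMF at 60 °C would then methylate the chelated C6 hydroxyl, giving benzyl 2-heptyl-6-methoxy-4-(prop-2-en-1-yloxy)benzoate F10. Pd(PPh3)4 with morpholine would cleave the allyl ether and return 14.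

Step 3. The risk is quenching of the dianion by proton transfer from the more acidic 1,3-diketone as it forms, together with O-acylation, leading to incomplete conversion. The fallback installs the octanoyl group by chelation-controlled C-acylation of a β-keto ester and then removes the ester. It sets out from 1: acylation of its lithium enolate (LiN(SiMe3)2, THF, −78 °C) with allyl 3-(1H-benzotriazol-1-yl)-3-oxopropanoate would give allyl 4-(2,2-dimethyl-4-oxo-4H-1,3-dioxin-6-yl)-3-oxobutanoate F11. MgCl2 and pyridine with octanoyl chloride 4 would C-acylate the carbon between ketone and ester to give allyl 2-[(2,2-dimethyl-4-oxo-4H-1,3-dioxin-6-yl)acetyl]-3-oxodecanoate F12. Pd(PPh3)4 with morpholine would remove the allyl group and trigger decarboxylation, returning 6.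

**Further compounds**

F1 | step 8 | allyl 3,5,7-trioxotetradecanoate | CCCCCCCC(=O)CC(=O)CC(=O)CC(=O)OCC=C
F2 | step 8 | allyl 2-heptyl-2-hydroxy-4,6-dioxocyclohexane-1-carboxylate | CCCCCCCC1(O)CC(=O)CC(=O)C1C(=O)OCC=C
F3 | step 8 | allyl 2-heptyl-4,6-dihydroxybenzoate | CCCCCCCc1cc(O)cc(O)c1C(=O)OCC=C
F4 | step 8 | allyl 2-heptyl-6-hydroxy-4-methoxybenzoate | CCCCCCCc1cc(OC)cc(O)c1C(=O)OCC=C
F5 | step 8 | 2-heptyl-6-hydroxy-4-methoxybenzoic acid | CCCCCCCc1cc(OC)cc(O)c1C(=O)O
F6 | step 7 | benzyl 3,5,7-trioxotetradecanoate | CCCCCCCC(=O)CC(=O)CC(=O)CC(=O)OCc1ccccc1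
F7 | step 7 | benzyl 2-heptyl-2-hydroxy-4,6-dioxocyclohexane-1-carboxylate | CCCCCCCC1(O)CC(=O)CC(=O)C1C(=O)OCc1ccccc1
F8 | step 7 | benzyl 2-heptyl-4,6-dihydroxybenzoate | CCCCCCCc1cc(O)cc(O)c1C(=O)OCc1ccccc1
F9 | step 7 | benzyl 2-heptyl-6-hydroxy-4-(prop-2-en-1-yloxy)benzoate | CCCCCCCc1cc(OCC=C)cc(O)c1C(=O)OCc1ccccc1
F10 | step 7 | benzyl 2-heptyl-6-methoxy-4-(prop-2-en-1-yloxy)benzoate | CCCCCCCc1cc(OCC=C)cc(OC)c1C(=O)OCc1ccccc1
F11 | step 3 | allyl 4-(2,2-dimethyl-4-oxo-4H-1,3-dioxin-6-yl)-3-oxobutanoate | C=CCOC(=O)CC(=O)CC1=CC(=O)OC(C)(C)O1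
F12 | step 3 | allyl 2-[(2,2-dimethyl-4-oxo-4H-1,3-dioxin-6-yl)acetyl]-3-oxodecanoate | CCCCCCCC(=O)C(C(=O)OCC=C)C(=O)CC1=CC(=O)OC(C)(C)O1
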